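**Proposed synthesis of 11-phenyl-1-(2,4,6-trihydroxyphenyl)undecan-1-one by benzannulation of ring A**

Plan
- Ring A is numbered C1 (acyl-bearing carbon) to C6, with the oxygens on C2, C4 and C6. The retrosynthesis first cuts the O-alkyl bonds of a 2-methoxy-6-ethoxy-4-hydroxy aryl ketone, then the ring bonds C1–C2 and C5–C6.
- Because oxygen sits on the alternate carbons C2, C4, C6 and the ketone on C1, atoms C2–C5 map onto a 1,1,3-trioxygenated butadiene and C6–C1 onto an ynone whose far alkyne carbon bears oxygen.
- The ynone is cut at the carbonyl–alkyne bond into ethoxyacetylene and the Weinreb amide of 11-phenylundecanoic acid; the diene goes back to 1,1-dimethoxyethene and acetyl chloride.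
- Forward: two two-step branches (diene, ynone) meet in a [4+2] benzannulation that builds the only new ring. BBr3 then frees the phenols; the phenylalkyl chain is bought intact.
- The target has no stereocentre, so no stereocontrol is required.

Key step: step 5

Assumption: 11-phenylundecanoic acid, ethoxyacetylene (hexane solution) and 1,1-dimethoxyethene are treated as catalogue chemicals.

Step 1
Reactants: 1 1,1-dimethoxyethene; 2 acetyl chloride
Product: 3 4,4-dimethoxybut-3-en-2-one
Conditions: NEt3 (1.2 equiv), Et2O, 0 °C → rt, slow addition of 2
Reagents that add atoms: none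
Why: C-acylation of a ketene acetal: the nucleophilic CH2 carbon of 1 attacks the acid chloride and NEt3 takes HCl from the dimethoxycarbenium intermediate, which leaves the conjugated acylketene acetal 3.

Step 2
Reactants: 3 4,4-dimethoxybut-3-en-2-one
Product: 4 1,1-dimethoxy-3-(trimethylsilyloxy)buta-1,3-diene
Conditions: Me3SiCl, NEt3, ZnCl2 (3 mol %), Et2O, rt → 35 °C; filtration, distillation under reduced pressure, no aqueous work-up
Reagents that add atoms: chlorotrimethylsilane, C[Si](C)(C)Cl
Why: Silyl enol ether formation under the conditions used for 2-silyloxybutadienes: the methyl group is the only enolisable position of 3, so O-silylation of its enol can give only the cross-conjugated diene 4.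

Step 3
Reactants: 5 11-phenylundecanoic acid
Product: 7 N-methoxy-N-methyl-11-phenylundecanamide, via 1-(11-phenylundecanoyl)imidazole 6 (not isolated)
Conditions: CDI (1.1 equiv), CH2Cl2, rt, 1 h; then MeNH(OMe)·HCl (1.3 equiv), rt, 12 h
Reagents that add atoms: N,O-dimethylhydroxylamine hydrochloride, CNOC.Cl
Why: Weinreb amide formation through the acyl imidazolide: CDI activates the acid with loss of CO2 and the N,O-dimethylhydroxylamine salt then displaces imidazole, the phenylalkyl chain being inert.

Step 4
Reactants: 7 N-methoxy-N-methyl-11-phenylundecanamide; 8 ethoxyacetylene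
Product: 11 1-ethoxy-13-phenyltridec-1-yn-3-one, via lithium ethoxyacetylide 9 (not isolated), via lithium hemiaminal chelate 10 (not isolated)
Conditions: 8 (1.6 equiv), n-BuLi (1.5 equiv), THF, −78 °C, 30 min; then 7, −78 → −20 °C; sat. aq. NH4Cl, −20 °C; chromatography on NEt3-deactivated silica
Reagents that add atoms: none
Why: Weinreb ketone synthesis: lithium ethoxyacetylide adds once to 7 because the five-membered lithium chelate 10 survives until the cold quench, a known route to alkoxyethynyl ketones.

Step 5
Reactants: 4 1,1-dimethoxy-3-(trimethylsilyloxy)buta-1,3-diene; 11 1-ethoxy-13-phenyltridec-1-yn-3-one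
Product: 14 1-(2-ethoxy-4-hydroxy-6-methoxyphenyl)-11-phenylundecan-1-one, via cyclohexadiene cycloadduct 12 (not isolated), via aryl trimethylsilyl ether 13 (not isolated)
Conditions: 4 (2.5 equiv), toluene, 75 °C, 16 h; then 1 M HCl, THF, 0 °C → rt
Reagents that add atoms: none
Why: Proposed new method: the closest known reaction type is the Diels–Alder benzannulation of 1,1-dialkoxy-3-silyloxybutadienes with acetylenic ketones and esters, which has not been shown for an ynone whose β-carbon carries an alkoxy group, so 11 is an untried and less electrophilic dienophile. Bond formation should start between the terminal CH2 of 4, made electron-rich by both the enol silyl ether and the ketene acetal, and the ethoxy-bearing alkyne carbon, which is the only electrophilic alkyne carbon because ketone pull and ethoxy push polarise the triple bond in the same sense; the acetal carbon then bonds to the α-carbon, either in one asynchronous [4+2] event or, at the stepwise limit, by Mukaiyama–Michael addition followed by 6-exo-trig closure of the allenolate carbon onto the dimethoxycarbenium ion. Ring A is thus closed intermolecularly through its new bonds C1–C2 and C5–C6, and cycloadduct 12 aromatises by 1,4-elimination of methanol, driven by the gain of the benzene ring, before dilute acid removes the silyl group from 13. No stereocentre is formed. The step needs regioselectivity only, and the matched polarity of the two partners secures it, so the acyl group ends up flanked by the methoxy and the ethoxy carbon with the free hydroxyl para to it. The temperature is held at 75 °C because ethoxyalkynes lose ethene by a retro-ene path above about 100 °C.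

Step 6
Reactants: 14 1-(2-ethoxy-4-hydroxy-6-methoxyphenyl)-11-phenylundecan-1-one
Product: 16 11-phenyl-1-(2,4,6-trihydroxyphenyl)undecan-1-one, via tris(dibromoboryl) aryl ether 15 (not isolated)
Conditions: BBr3 (5 equiv), CH2Cl2, −78 °C → rt; then H2O, 0 °C
Reagents that add atoms: none
Why: Lewis-acid dealkylation of aryl ethers with BBr3: boron coordinates each ether oxygen, bromide removes the methyl and the ethyl group by SN2 (both ortho ethers being assisted by chelation to the ketone), and water hydrolyses the aryloxyboron bromides to the three phenols.

Compound list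
1 | 1,1-dimethoxyethene | C=C(OC)OC | starting material
2 | acetyl chloride | CC(=O)Cl | starting material
3 | 4,4-dimethoxybut-3-en-2-one | CC(=O)C=C(OC)OC | intermediate
4 | 1,1-dimethoxy-3-(trimethylsilyloxy)buta-1,3-diene | C=C(O[Si](C)(C)C)C=C(OC)OC | intermediate
5 | 11-phenylundecanoic acid | OC(=O)CCCCCCCCCCc1ccccc1 | starting material
6 | 1-(11-phenylundecanoyl)imidazole | O=C(CCCCCCCCCCc1ccccc1)n1ccnc1 | intermediate
7 | N-methoxy-N-methyl-11-phenylundecanamide | CON(C)C(=O)CCCCCCCCCCc1ccccc1 | intermediate
8 | ethoxyacetylene | CCOC#C | starting material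
9 | lithium ethoxyacetylide | CCOC#C[Li] | intermediate
10 | lithium 1-ethoxy-3-[methoxy(methyl)amino]-13-phenyltridec-1-yn-3-olate (racemic, transient chelate) | CCOC#CC(O[Li])(N(C)OC)CCCCCCCCCCc1ccccc1 | intermediate
11 | 1-ethoxy-13-phenyltridec-1-yn-3-one | CCOC#CC(=O)CCCCCCCCCCc1ccccc1 | intermediate
12 | 1-[2-ethoxy-6,6-dimethoxy-4-(trimethylsilyloxy)cyclohexa-1,4-dien-1-yl]-11-phenylundecan-1-one | CCOC1=C(C(=O)CCCCCCCCCCc2ccccc2)C(OC)(OC)C=C(O[Si](C)(C)C)C1 | intermediate
13 | 1-[2-ethoxy-6-methoxy-4-(trimethylsilyloxy)phenyl]-11-phenylundecan-1-one | CCOc1cc(O[Si](C)(C)C)cc(OC)c1C(=O)CCCCCCCCCCc1ccccc1 | intermediate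
14 | 1-(2-ethoxy-4-hydroxy-6-methoxyphenyl)-11-phenylundecan-1-one | CCOc1cc(O)cc(OC)c1C(=O)CCCCCCCCCCc1ccccc1 | intermediate
15 | 11-phenyl-1-[2,4,6-tris(dibromoboryloxy)phenyl]undecan-1-one | O=C(CCCCCCCCCCc1ccccc1)c1c(OB(Br)Br)cc(OB(Br)Br)cc1OB(Br)Br | intermediate
16 | 11-phenyl-1-(2,4,6-trihydroxyphenyl)undecan-1-one | O=C(CCCCCCCCCCc1ccccc1)c1c(O)cc(O)cc1O | target

Total step count: 6
Longest linear sequence: 4 steps (5 → 7 → 11 → 14 → 16; the diene branch 1 → 3 → 4 → 14 → 16 is equally long)

Steps most likely to fail

Step 5 (key step). The cycloaddition may stall because the ethoxy donor raises the LUMO of the alkyne. Longer or hotter reaction would let the ynol ether fragment by retro-ene loss of ethene and the acid-sensitive diene decompose before the two components join. The fallback uses known chemistry only; it sets out from acid 5 and returns at target 16. Acid 5 is converted with (COCl)2 and catalytic DMF in CH2Cl2 into 11-phenylundecanoyl chloride F1. F1 acylates 1,3,5-trimethoxybenzene under AlCl3 in CH2Cl2 at 0 °C (Friedel–Crafts acylation) to give 11-phenyl-1-(2,4,6-trimethoxyphenyl)undecan-1-one F2. BBr3 in CH2Cl2, as in step 6, then removes the three methyl groups and gives 16.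

Step 4. The tetrahedral adduct may collapse before the quench, leading to a second acetylide addition. The ynol ether may also hydrate to a β-keto ester on contact with acid during work-up or on silica. The fallback sets out from 7 and returns at 11. Reduction of 7 with i-Bu2AlH in THF at −78 °C should give 11-phenylundecanal F3. Lithium ethoxyacetylide 9 adds to F3 at −78 °C to give racemic 1-ethoxy-13-phenyltridec-1-yn-3-ol F4. MnO2 in CH2Cl2 at room temperature then oxidises the propargylic alcohol to 11, which is obtained by filtration alone, without aqueous acid.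

Step 1. HCl liberated during the acylation may add to the ketene acetal or start its polymerisation, and a second acylation of the product may compete. The fallback sets out from 2 and returns at 3. Addition of 2 to 1,1-dichloroethene with AlCl3 in CH2Cl2 should give 4,4,4-trichlorobutan-2-one F5, which loses HCl on distillation to 4,4-dichlorobut-3-en-2-one F6. NaOMe (2 equiv) in MeOH at 0 °C then replaces both vinylic chlorides by addition–elimination and delivers 3.

Further compounds
F1 | step 5 | 11-phenylundecanoyl chloride | O=C(Cl)CCCCCCCCCCc1ccccc1
F2 | step 5 | 11-phenyl-1-(2,4,6-trimethoxyphenyl)undecan-1-one | COc1cc(OC)c(C(=O)CCCCCCCCCCc2ccccc2)c(OC)c1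
F3 | step 4 | 11-phenylundecanal | O=CCCCCCCCCCCc1ccccc1
F4 | step 4 | 1-ethoxy-13-phenyltridec-1-yn-3-ol (racemic) | CCOC#CC(O)CCCCCCCCCCc1ccccc1
F5 | step 1 | 4,4,4-trichlorobutan-2-one | CC(=O)CC(Cl)(Cl)Cl
F6 | step 1 | 4,4-dichlorobut-3-en-2-one | CC(=O)C=C(Cl)Cl
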